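The constants of this flask are few: c_L is held at 19 mM and G is charged at 0.16 M, and the earlier runs give readings of Q, so the time constant I can read is that of the rise of Q.

in all of them: L 19 mM (held)
- violet: G 0.22 M; temperature −14 °C; run made earlier
- grey: G 0.35 M; temperature 0 °C; run made earlier
- cedar: G 0.16 M; temperature −20 °C; time 3.0 h
- birch: G 0.16 M; temperature 5 °C; time 3.0 h

violet run (percent of the G charged)

| time / h | Q / % |
|---|---|
| 0.200 | 24.3 |
| 0.667 | 33.8 |
| 1.00 | 34.4 |
| 1.50 | 34.0 |
| 2.50 | 35.1 |

grey run (percent of the G charged)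

| time / min | Q / % |
|---|---|
| 12.0 | 10.7 |
| 20.0 | 11.3 |
| 30.0 | 11.0 |
| 40.0 | 10.7 |
| 60.0 | 11.0 |

(readings scatter by 0.5 percentage points)

- which of the two there is more of at the end, cedar (D / Q)
- which of the two there is more of at the end, birch (D / Q)
- amount of Q at the end, in percent of the G charged, cedar
- amount of Q at the end, in percent of the G charged, birch

In the violet run at −14 °C, Q stands at 24.3 % after 0.200 h against a plateau read near 34.5 %, so I read 0.114 h as the half-time of the rise of Q in the violet run, taken as a single exponential. Cedar at −20 °C and with less G may run slower than that by a factor these readings do not give, but its 3.0 h is 26.4 such half-times, so I expect the plateau in cedar and in birch, and the question becomes the split, not the time.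

The forecast gives Q with 50 % of Q for cedar and D with 10 % of Q for birch, on the ground that “Both runs reach a plateau, so G is used up”.

Cedar ends with Q 49.2 % against D 21.3 %, and birch with Q 13.0 % against D 77.9 %.

    L ⇌ Z, rate k1*(csat - [Z]) (kL = 0.0114 s⁻¹)
    G + Z → Q (k = 0.0730 L mol⁻¹ s⁻¹, Ea = 56.0 kJ mol⁻¹)
    G → D (k = 2.56 × 10⁻⁴ s⁻¹, Ea = 77.0 kJ mol⁻¹)
    G + Q → X (k = 0.00487 L mol⁻¹ s⁻¹, Ea = 53.0 kJ mol⁻¹)
    Z → J (k = 0.00204 s⁻¹, Ea = 69.0 kJ mol⁻¹)
    (constants at −20 °C)

In cedar, G is down to 0.0141 % at 1.50 h, which is an average half-life of G of 0.117 h over that time, beside the half-time 0.114 h of the rise of Q read from the violet run, and Q stands at 49.2 % then and at 49.2 % at 3.00 h. Carried to the neighbouring flask, which is cedar with 0.64 M of G, the violet half-time gives the same count of 26.4, so I expect a plateau by 3.0 h, and 0 % of the G is left there; yet Q in that flask ends at 18.5 %, while X, the species holding most of the G there, stands at 54.3 %.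

The runs stem from a simulated flask on assumed constants; noise was put on by code.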